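From 5.00 min on, the autumn flask, which is the flask asked about, shows no trend I can tell from the scatter: links average 49.9 % and first end groups 49.7 %. The dawn flask, richer in second end groups, averages 66.8 % and 32.2 % from 4.00 min to 12.0 min. In autumn that means 0.359 M of links and, if protic impurity has taken its whole charge, 0.145 M of second end groups. I freeze this plateau in one number, the plateau quotient, an apparent equilibrium constant: links times released group over first end groups times second end groups, with released group set equal to links and second end groups counted as charge less protic impurity less links. Autumn reads 2.50, and dawn, from a different charge, reads 2.47.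

| flask | first end groups | second end groups | protic impurity | remark | time |
|---|---|---|---|---|---|
| autumn | 0.72 M | 0.72 M | 0.216 M | the very flask that is asked about, followed so far |  |
| dawn | 0.72 M | 1.1 M | 0.216 M | run made earlier |  |
| flask | 0.72 M | 0.720 M | 0.216 M |  | 20 min |

| run | time / min | links / % | first end groups / % |
|---|---|---|---|
| autumn | 1.50 | 41.0 | 58.7 |
| autumn | 3.00 | 49.2 | 50.5 |
| autumn | 5.00 | 51.1 | 48.1 |
| autumn | 6.00 | 49.2 | 49.3 |
| autumn | 8.00 | 49.9 | 51.1 |
| autumn | 10.0 | 50.9 | 50.0 |
| autumn | 12.0 | 48.5 | 50.0 |
| dawn | 1.50 | 57.6 | 42.4 |
| dawn | 2.50 | 63.6 | 34.2 |
| dawn | 4.00 | 66.6 | 31.8 |
| dawn | 6.00 | 67.9 | 31.7 |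
| dawn | 8.00 | 66.4 | 32.4 |
| dawn | 12.0 | 66.2 | 32.8 |
| dawn | 20.0 | 64.6 | 36.2 |

(scatter of a reading: 1 percentage point)

- south-west: at 20 min take out 90 % of the released group then present, then wait 10 min
- south: at 20 min add first end groups, 50.0 % of the amount charged, then wait 10 min
- east: at 20 min add second end groups, 100 % of the amount charged, then wait 10 min
- north-west: change nothing and wait 10 min more

- links, in percent of the first end groups first charged, at 20 min
- the remedy with the largest gain of links, or "none" below 2 percentage points (south-west / south / east / north-west / none)
- links present, in percent of the first end groups first charged, after south-west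
- links present, in percent of the first end groups first charged, after east

- amounts and yields of links count idle adduct too
- what is added takes up no volume worth counting
- the numbers in the tables scatter by 1 percentage point (one standard deviation)
- on the list of suspects stand: first end groups + second end groups <-> links + released group; second end groups + links <-> idle adduct; second end groups + protic impurity -> quenched reagent

Holding the quotient, I commit to about 49.9 % at 20 min, and to links of 60.5 % after south-west, 56.4 % after south and 75.7 % after east, so east leads. Turned round, the quotient puts east at south-west's reckoned level if, of the 0.720 M added, just 0.198 M stayed usable. The dawn flask carries 0.380 M more second end groups than autumn and reads higher than south-west's reckoned level, so I reckon the autumn flask far from that outcome.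

The forecast says 49.5 % (range 46.5 % to 51.5 %), names east, and gives 60 % (56 % to 63 %) after south-west and 75 % (71 % to 79 %) after east, widening its ranges on the low side for dawn's last reading, “possibly noise or a slow loss”; my figures lie within a point of these.

The flask gives 48.8 %, with east first at a gain of 29 percentage points, 58.0 % after south-west and 77.3 % after east.

    first end groups + second end groups ⇌ links + released group (K = 1.30, k = 0.0180 L mol⁻¹ s⁻¹)
    second end groups + links ⇌ idle adduct, settled at all times (K = 9.50 L mol⁻¹)
    second end groups + protic impurity → quenched reagent (k = 0.00200 L mol⁻¹ s⁻¹)

Carried to the neighbour charged with 0.43 M of first end groups, the quotient reckons 66.0 % of links, and that flask holds 67.1 %. The autumn flask, though, is not at rest: at 20 min it still has 71 % of its protic impurity unbound, and waiting 10 min changes links by −1.1 points. Reckoned from its simulated amounts, the quotient sinks from 2.19 to 1.03 at 200 min, when protic impurity is down to 8.57 % and links stand at 41.4 %.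

(Readings and results are simulated for substances that don't exist; noise was put on by code.)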